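- Two questions stand for the flask, and the reckoning below follows Q to answer them.

| flask | X | D | remark | time |
|---|---|---|---|---|
| Tuesday's | 0.034 M | 0.10 M | run made earlier |  |
| Saturday's | 0.075 M | 0.10 M | run made earlier |  |
| Sunday's | 0.050 M | 0.20 M | run made earlier |  |
| flask | 0.050 M | 0.100 M |  | 40 h |

| run | time / h | X / % | Z / % | J / % | L / % | Q / % |
|---|---|---|---|---|---|---|
| Tuesday's | 4.00 | 53 | 11 | 2 | 26 | 6 |
| Tuesday's | 6.00 | 48 | 12 | 5 | 29 | 12 |
| Tuesday's | 8.00 | 36 | 15 | 11 | 27 | 18 |
| Tuesday's | 15.0 | 30 | 17 | 7 | 21 | 24 |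
| Tuesday's | 20.0 | 24 | 13 | 14 | 18 | 25 |
| Tuesday's | 30.0 | 20 | 15 | 12 | 18 | 34 |
| Tuesday's | 50.0 | 19 | 17 | 14 | 12 | 43 |
| Saturday's | 4.00 | 53 | 10 | 4 | 21 | 13 |
| Saturday's | 6.00 | 43 | 14 | 8 | 19 | 20 |
| Saturday's | 8.00 | 39 | 13 | 8 | 14 | 24 |
| Saturday's | 15.0 | 32 | 10 | 6 | 10 | 38 |
| Saturday's | 20.0 | 26 | 10 | 6 | 11 | 42 |
| Saturday's | 30.0 | 23 | 16 | 3 | 5 | 53 |
| Saturday's | 50.0 | 18 | 12 | 8 | 0 | 57 |
| Sunday's | 4.00 | 30 | 15 | 15 | 28 | 13 |
| Sunday's | 12.0 | 9 | 22 | 27 | 23 | 19 |
| Sunday's | 20.0 | 4 | 20 | 26 | 22 | 19 |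
| Sunday's | 30.0 | 9 | 23 | 31 | 15 | 28 |
| Sunday's | 50.0 | 4 | 23 | 29 | 16 | 28 |

(standard deviation of a reading: 2 percentage points)

- the species in which most of what was charged as X, at 40 h sits (Q / Z / L / J / X)
- the largest share itself, whichever of these holds it, in percent of the X charged

- percent here means X units held: one Q counts as two
- the numbers in the tables scatter with a standard deviation of 2 percentage points

- My assumption is that one Q forms from one X and one L, with rate k·cX·cL. One Q counts as two, so replacing the curves by their means gives k as the Q gain divided by two, then by the charge of X, the elapsed time, mean X and mean L, both as fractions of the charge.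
- From 20.0 h to 50.0 h, Tuesday's run gives 2.74 /M/h. Saturday's run, with twice Tuesday's charge of X at the same charge of D, gives 2.75 /M/h. These are two independent ways to one number, so I carry their mean, 2.75 /M/h, as the Q constant, a second-order rate constant.
- With mean L squared in place of mean X times mean L, the runs part: 3.92 /M/h against 11.0 /M/h.
- The flask's charge of X lies a fraction 0.390 of the way from Tuesday's to Saturday's. Interpolating gives Q 31.6% at 20.0 h, and X 21.2% and L 12.9% at 30.0 h, the midpoint of the window. The Q constant adds 15 points, so I expect Q 46.7% at 40 h, more than those values of X and L, and Q is the species I name.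
- The forecast says Q at 46%, interpolating Q directly, and it takes L to Q “in a step that is second order in L”, where my step is X with L.
- The flask gives Q at 47.9%.

    D + Z → J (k = 5.04 × 10⁻⁴ /M/min)
    X + D → L (k = 0.0281 /M/min)
    X + L → Q (k = 0.0407 /M/min)
    D + L → J (k = 0.0226 /M/min)
    D → E (k = 1.96 × 10⁻⁶ /min)
    X + D → Z (k = 0.0101 /M/min)
    D → G (k = 0.00270 /min)

- Between 20.0 h and 40 h, the means of the flask's end values are X 22.0% and L 12.0%. The Q constant then gives a gain of 15 points, against an actual 12 points. The neighbouring flask is the same charge read at 96.0 h. From 40 h to that reading the means of the end values are X 15.8% and L 6.09%, so the reckoning, added to the flask's Q at 40 h, gives Q 62.7%, and that neighbouring flask holds Q at 59.5%.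

The readings were generated by integration on assumed constants.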